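Remark (assumption on the chemistry): compounds 1, 3 and 8 are taken as commercial; "l‑menthyl" means (1R,2S,5R)‑2‑isopropyl‑5‑methylcyclohexyl, and the target lactone is numbered O1, C2(=O), C3, C4, C5.

## Analysis of the target

Target 18 is a γ‑butyrolactone (O1–C2(=O)–C3–C4–C5). C3 carries a tertiary hydroxyl and a 4‑hydroxy‑3‑methoxybenzyl group, C4 a 4‑hydroxy‑3‑methoxybenzoyl group, and C5 is an unsubstituted CH2. There are two adjacent stereocentres, C3 (fully substituted, S) and C4 (S). From the SMILES, the C3 hydroxyl and the C4 aroyl group lie on the same face of the ring, with the benzyl group and the C4 hydrogen on the other. The atoms HO–C3–C4–C(=O)Ar form a β‑hydroxy ketone whose carbinol carbon is quaternary. This is the feature the route uses: O–C3–C4–C=O, cis across the C3–C4 ring bond, is the retron of a 2‑isoxazoline fused to the lactone at C3–C4, i.e. a nitrile oxide added across a C3=C4 butenolide. The aldol unit is also the main liability. Retro‑aldol cleavage of C3–C4 gives an achiral α‑keto ester and so erases both stereocentres, C4–H is α to an aryl ketone and can epimerise, and loss of the tertiary hydroxyl gives a butenolide. The free guaiacyl phenols are oxidation‑sensitive. The problem is therefore to create the quaternary carbinol C3 and its neighbour C4 together, with relative and absolute control, and to unmask ketone and phenols only under neutral conditions.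

## Retrosynthetic reasoning

**18 from 17.** The two phenolic O–H bonds are traced back to benzyl ethers. Hydrogenolysis is neutral, so the aldol unit is not put at risk in the last step, and the benzyl‑protected aryl building blocks 1 and 8 are commercial.

**17 from 15 (through 16).** The β‑hydroxy ketone is not made by an aldol reaction. The C3–OH and the ketone C=O are traced back to the O–N and C=N bonds of the fused 2‑isoxazoline 15. In 15 the aldol unit is locked: it cannot undergo retro‑aldol cleavage and the ring‑fusion hydrogen is not α to a ketone. The forward reaction must cleave N–O and hydrolyse imine 16 without reducing it.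

**15 from 12 (through 13 and 14).** The lactone CH2 is traced back to an acetal carbon bearing the chiral alkoxy group. That group differentiates the two faces of the alkene in the key step, and it sits on the one ring carbon that must end as CH2–O. The forward sequence is acidic hydrolysis to lactol 13, hydride reduction of its open aldehyde form to 14, and relactonisation.

**12 from 7 and 11 (key disconnection).** Both isoxazoline bonds to the lactone are cut: C6a–O1 and C3a–C3. Cutting here delivers both stereocentres, the C3 oxygen and the whole aroyl arm in one operation, from a flat monocyclic butenolide 7 and the linear dipole 11. The cis relationship follows from suprafacial addition to a ring alkene. The benzyl group on C3 of 7 makes the alkene trisubstituted, which directs the dipole oxygen to that carbon. The C5 alkoxy group of 7 fixes the face.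

**11 from 9 and 8.** Nitrile oxide 11 is made in the flask from oxime 9 through hydroximoyl chloride 10; 9 comes from aldehyde 8.

**7 from 5 and 6.** The C3–CH2 bond of 7 is an sp2–sp3 bond next to a carbonyl and is cut as a cross‑coupling between vinyl bromide 5 and benzylic organozinc 6. An enolate alkylation is not possible on the butenolide. Organozinc 6 comes from chloride 2 and alcohol 1; bromide 5 comes from 3 by bromination and dehydrobromination through 4.

## Alternatives that were turned down

**Alternative 1:** the textbook lignan route. C4–C(aryl) is cut as a conjugate addition of an acyl anion equivalent, C3–CH2Ar as an enolate alkylation and C3–OH as an enolate oxidation. In the forward direction the lithium derivative of dithiane A1 adds to 3, the enolate is trapped with 2, and reductive removal of the auxiliary gives trans lactone A2. The enolate of A2 is then oxidised with an electrophilic oxygen source and the dithiane is hydrolysed. It was turned down because the C4 substituent of A2 is a quaternary carbon carrying an aryl group and two sulfur atoms, so the oxidant attacks the enolate face away from it. The hydroxyl then ends trans to the C4 carbon arm, which is the C3 epimer of the target, and no element in the substrate enforces the cis arrangement. The three bonds at C3 and C4 are also made one at a time, and the dithiane must be removed by thiophilic or oxidative reagents at the end, on a retro‑aldol‑prone compound with electron‑rich arenes.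

**Alternative 2:** the C3–C4 bond is cut in the aldol sense within one molecule, which leads to the achiral, acyclic keto ester A3. The forward key step is a catalytic asymmetric intramolecular aldol addition of the aryl ketone enolate to the α‑keto ester carbonyl, closing the five‑membered lactone. It is the shortest route on paper. It was turned down for four reasons:
- The enolate of A3 carries a β‑acyloxy leaving group and should expel the arylpyruvate carboxylate by E1cB faster than it cyclises.
- The arylpyruvate half exists largely as its aryl‑conjugated enol, which removes the electrophile.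
- Aryl ketones are poor donors for enamine catalysis, so there is no close handle for absolute control.
- The aldol step is reversible, so any enantiomeric enrichment could be lost.

**Alternative 3:** the same C3–C4 bond is cut between two fragments. Enol silane A5 adds to arylpyruvate A4 in a Mukaiyama aldol reaction under a chiral divalent copper bis(oxazoline) Lewis acid that binds the α‑keto ester in a two‑point fashion. This gives A6, which is desilylated and lactonised. It was turned down because A4 is a benzylic, strongly enolised keto ester, and its enol competes for the Lewis acid. The substitution pattern (a benzyl ketone acceptor and a β‑silyloxy enol silane that can eliminate to an aryl vinyl ketone) leaves both the syn/anti and the facial outcome open. The step count is no lower than in the chosen route, and the cis relationship is not guaranteed by mechanism as it is in a cycloaddition.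

Key step: step 5

## Steps

Step 1
Reactants: 1 4‑(benzyloxy)‑3‑methoxybenzyl alcohol
Product: 2 4‑(benzyloxy)‑3‑methoxybenzyl chloride
Conditions: SOCl2, CH2Cl2, 0 °C to rt
Reagents that add atoms: thionyl chloride, O=S(Cl)Cl
Why: Chlorosulfite formation and chloride substitution at an electron‑rich benzylic carbon; the labile chloride is used at once.

Step 2
Reactants: 3 (5R)‑5‑(l‑menthyloxy)furan‑2(5H)‑one
Product: 5 (5R)‑3‑bromo‑5‑(l‑menthyloxy)furan‑2(5H)‑one, via trans‑3,4‑dibromolactone 4 (not isolated)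
Conditions: Br2, CH2Cl2, 0 °C to rt; then Et3N, 0 °C
Reagents that add atoms: bromine, BrBr
Why: Bromination–dehydrobromination of an enone: anti addition of bromine to C3=C4, then base removes the acidic C3–H and expels the C4 bromide, leaving the vinylic bromide at C3; C5 is not involved.

Step 3
Reactants: 2 4‑(benzyloxy)‑3‑methoxybenzyl chloride; 5 (5R)‑3‑bromo‑5‑(l‑menthyloxy)furan‑2(5H)‑one
Product: 7 (5R)‑3‑[4‑(benzyloxy)‑3‑methoxybenzyl]‑5‑(l‑menthyloxy)furan‑2(5H)‑one, via benzylzinc chloride 6 (not isolated)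
Conditions: 2, Zn dust, LiCl, THF, 25 °C; then 5, Pd(PPh3)4 (5 mol %), THF, 25 °C
Reagents that add atoms: none
Why: Negishi coupling: LiCl‑assisted zinc insertion into the benzylic C–Cl bond gives 6, which transmetalates to the vinylpalladium bromide formed by oxidative addition of zerovalent palladium into C3–Br of 5; reductive elimination forms the sp2–sp3 bond under neutral conditions that leave the C5 acetal alone.

Step 4
Reactants: 8 4‑(benzyloxy)‑3‑methoxybenzaldehyde
Product: 9 (E)‑4‑(benzyloxy)‑3‑methoxybenzaldehyde oxime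
Conditions: NH2OH·HCl, NaOAc, EtOH/H2O, rt
Reagents that add atoms: hydroxylamine hydrochloride, NO.Cl
Why: Oxime condensation under thermodynamic control gives the (E)‑aldoxime.

Step 5
Reactants: 9 (E)‑4‑(benzyloxy)‑3‑methoxybenzaldehyde oxime; 7 (5R)‑3‑[4‑(benzyloxy)‑3‑methoxybenzyl]‑5‑(l‑menthyloxy)furan‑2(5H)‑one
Product: 12 (3aR,4R,6aS)‑6a‑[4‑(benzyloxy)‑3‑methoxybenzyl]‑3‑[4‑(benzyloxy)‑3‑methoxyphenyl]‑4‑(l‑menthyloxy)‑3a,4‑dihydrofuro[3,4‑d]isoxazol‑6(6aH)‑one, via hydroximoyl chloride 10 (not isolated), via nitrile oxide 11 (not isolated)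
Conditions: 9 (2.5 equiv), NCS, DMF, rt; then 7, KHCO3 (solid), EtOAc, rt to 40 °C
Reagents that add atoms: none
Why: Oxime 9 is chlorinated to 10, which loses HCl on the solid base to release nitrile oxide 11 at low stationary concentration; 11 adds across C3=C4 of 7 (C6a and C3a of 12) in a concerted, asynchronous (3+2) cycloaddition (Huisgen nitrile oxide cycloaddition), the closest known type being nitrile oxide additions to 5‑alkoxyfuran‑2(5H)‑ones. The isoxazoline ring is closed by the cycloaddition itself, its two new bonds (C6a–O1 and C3a–C3) forming in one suprafacial event, so the 5/5 ring fusion can only be cis. This fixes the relative configuration: the oxygen on C6a and the aryl‑bearing carbon on C3a share one face and later become the cis hydroxyl and aroyl groups. The absolute configuration of both centres is controlled by the (5R)‑menthyloxy group of 7, which shields its own face of the flat butenolide so that the dipole adds anti to it. The regioselectivity needed is oxygen to C3 and carbon to C4 of 7: C3 is the fully substituted, benzyl‑bearing α‑carbon and C4 the less hindered β‑carbon, so the bulkier carbon terminus of the dipole should bond to C4, in line with the acrylate‑type polarisation in which the dipole carbon joins the β‑carbon. Dimerisation of 11 to the furoxan is the competing path; slow release of the dipole holds it back, and excess 9 compensates for the lower reactivity of the trisubstituted alkene.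

Step 6
Reactants: 12 (3aR,4R,6aS)‑6a‑[4‑(benzyloxy)‑3‑methoxybenzyl]‑3‑[4‑(benzyloxy)‑3‑methoxyphenyl]‑4‑(l‑menthyloxy)‑3a,4‑dihydrofuro[3,4‑d]isoxazol‑6(6aH)‑one
Product: 13 (3aR,6aS)‑6a‑[4‑(benzyloxy)‑3‑methoxybenzyl]‑3‑[4‑(benzyloxy)‑3‑methoxyphenyl]‑4‑hydroxy‑3a,4‑dihydrofuro[3,4‑d]isoxazol‑6(6aH)‑one (mixture of C4 anomers)
Conditions: aq. HCl (3 M), 1,4‑dioxane, 70 °C
Reagents that add atoms: water, O
Why: Acid hydrolysis of the acylal‑type acetal (protonation of the menthyloxy oxygen, acyloxy‑stabilised oxocarbenium ion, capture by water); isoxazoline, lactone and aryl benzyl ethers tolerate dilute aqueous acid, and only the cis‑fused lactol can ring‑close, so the ring fusion is retained.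

Step 7
Reactants: 13 (3aR,6aS)‑6a‑[4‑(benzyloxy)‑3‑methoxybenzyl]‑3‑[4‑(benzyloxy)‑3‑methoxyphenyl]‑4‑hydroxy‑3a,4‑dihydrofuro[3,4‑d]isoxazol‑6(6aH)‑one
Product: 15 (3aS,6aS)‑6a‑[4‑(benzyloxy)‑3‑methoxybenzyl]‑3‑[4‑(benzyloxy)‑3‑methoxyphenyl]‑3a,4‑dihydrofuro[3,4‑d]isoxazol‑6(6aH)‑one, via hydroxy acid 14 (not isolated)
Conditions: NaBH4, EtOH/THF, 0 °C; then aq. HCl (1 M), rt
Reagents that add atoms: none
Why: Reduction of a pseudo‑acid: in the hydride medium the lactol opens to the aldehyde carboxylate, whose aldehyde is reduced much faster than the C=N bond or the carboxylate; acidification closes the γ‑lactone, which only the cis hydroxy acid 14 can do.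

Step 8
Reactants: 15 (3aS,6aS)‑6a‑[4‑(benzyloxy)‑3‑methoxybenzyl]‑3‑[4‑(benzyloxy)‑3‑methoxyphenyl]‑3a,4‑dihydrofuro[3,4‑d]isoxazol‑6(6aH)‑one
Product: 17 (3S,4S)‑4‑[4‑(benzyloxy)‑3‑methoxybenzoyl]‑3‑[4‑(benzyloxy)‑3‑methoxybenzyl]‑3‑hydroxydihydrofuran‑2(3H)‑one, via hydroxy imine 16 (not isolated)
Conditions: H2 (1 atm), Raney Ni, B(OH)3, MeOH/THF/H2O, rt
Reagents that add atoms: water, O
Why: Hydrogenolytic N–O cleavage of a 2‑isoxazoline to β‑hydroxy imine 16 and its hydrolysis in the boric acid buffer, which binds the ammonia and keeps the medium near neutral, so that neither retro‑aldol cleavage nor C4 epimerisation is triggered; both stereocentres come unchanged from 15.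

Step 9
Reactants: 17 (3S,4S)‑4‑[4‑(benzyloxy)‑3‑methoxybenzoyl]‑3‑[4‑(benzyloxy)‑3‑methoxybenzyl]‑3‑hydroxydihydrofuran‑2(3H)‑one
Product: 18 (3S,4S)‑3‑hydroxy‑4‑(4‑hydroxy‑3‑methoxybenzoyl)‑3‑(4‑hydroxy‑3‑methoxybenzyl)dihydrofuran‑2(3H)‑one
Conditions: H2 (1 atm), Pd/C (10 %), EtOAc/EtOH, rt
Reagents that add atoms: none
Why: Hydrogenolysis of the two aryl benzyl ethers under neutral conditions; the electron‑rich aryl ketone, the tertiary alcohol and the lactone are not reduced at 1 atm in a non‑acidic solvent.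

## Compound list

1 | 4‑(benzyloxy)‑3‑methoxybenzyl alcohol | COc1cc(CO)ccc1OCc1ccccc1 | starting material
2 | 4‑(benzyloxy)‑3‑methoxybenzyl chloride | COc1cc(CCl)ccc1OCc1ccccc1 | intermediate
3 | (5R)‑5‑(l‑menthyloxy)furan‑2(5H)‑one | O=C1O[C@@H](O[C@@H]2C[C@H](C)CC[C@H]2C(C)C)C=C1 | starting material
4 | (3S,4S,5R)‑3,4‑dibromo‑5‑(l‑menthyloxy)dihydrofuran‑2(3H)‑one (expected major trans dibromide, not isolated) | O=C1O[C@@H](O[C@@H]2C[C@H](C)CC[C@H]2C(C)C)[C@H](Br)[C@H]1Br | intermediate
5 | (5R)‑3‑bromo‑5‑(l‑menthyloxy)furan‑2(5H)‑one | O=C1O[C@@H](O[C@@H]2C[C@H](C)CC[C@H]2C(C)C)C=C1Br | intermediate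
6 | [4‑(benzyloxy)‑3‑methoxybenzyl]zinc chloride (LiCl complex in THF, not isolated) | COc1cc(C[Zn]Cl)ccc1OCc1ccccc1 | intermediate
7 | (5R)‑3‑[4‑(benzyloxy)‑3‑methoxybenzyl]‑5‑(l‑menthyloxy)furan‑2(5H)‑one | O=C1O[C@@H](O[C@@H]2C[C@H](C)CC[C@H]2C(C)C)C=C1Cc1ccc(OCc2ccccc2)c(OC)c1 | intermediate
8 | 4‑(benzyloxy)‑3‑methoxybenzaldehyde | COc1cc(C=O)ccc1OCc1ccccc1 | starting material
9 | (E)‑4‑(benzyloxy)‑3‑methoxybenzaldehyde oxime | COc1cc(/C=N/O)ccc1OCc1ccccc1 | intermediate
10 | (Z)‑4‑(benzyloxy)‑N‑hydroxy‑3‑methoxybenzimidoyl chloride (not isolated) | COc1cc(/C(Cl)=N/O)ccc1OCc1ccccc1 | intermediate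
11 | 4‑(benzyloxy)‑3‑methoxybenzonitrile oxide (not isolated) | COc1cc(C#[N+][O-])ccc1OCc1ccccc1 | intermediate
12 | (3aR,4R,6aS)‑6a‑[4‑(benzyloxy)‑3‑methoxybenzyl]‑3‑[4‑(benzyloxy)‑3‑methoxyphenyl]‑4‑(l‑menthyloxy)‑3a,4‑dihydrofuro[3,4‑d]isoxazol‑6(6aH)‑one | COc1cc(C[C@@]2(ON=C3c4ccc(OCc5ccccc5)c(OC)c4)C(=O)O[C@@H](O[C@@H]4C[C@H](C)CC[C@H]4C(C)C)[C@@H]23)ccc1OCc1ccccc1 | intermediate
13 | (3aR,6aS)‑6a‑[4‑(benzyloxy)‑3‑methoxybenzyl]‑3‑[4‑(benzyloxy)‑3‑methoxyphenyl]‑4‑hydroxy‑3a,4‑dihydrofuro[3,4‑d]isoxazol‑6(6aH)‑one (C4 anomers) | COc1cc(C[C@@]2(ON=C3c4ccc(OCc5ccccc5)c(OC)c4)C(=O)OC(O)[C@@H]23)ccc1OCc1ccccc1 | intermediate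
14 | (4S,5S)‑5‑[4‑(benzyloxy)‑3‑methoxybenzyl]‑3‑[4‑(benzyloxy)‑3‑methoxyphenyl]‑4‑(hydroxymethyl)‑4,5‑dihydroisoxazole‑5‑carboxylic acid (sodium salt in the flask, not isolated) | COc1cc(C[C@@](ON=C2c3ccc(OCc4ccccc4)c(OC)c3)(C(=O)O)[C@@H]2CO)ccc1OCc1ccccc1 | intermediate
15 | (3aS,6aS)‑6a‑[4‑(benzyloxy)‑3‑methoxybenzyl]‑3‑[4‑(benzyloxy)‑3‑methoxyphenyl]‑3a,4‑dihydrofuro[3,4‑d]isoxazol‑6(6aH)‑one | COc1cc(C[C@@]2(ON=C3c4ccc(OCc5ccccc5)c(OC)c4)C(=O)OC[C@@H]23)ccc1OCc1ccccc1 | intermediate
16 | (3S,4S)‑3‑[4‑(benzyloxy)‑3‑methoxybenzyl]‑4‑{[4‑(benzyloxy)‑3‑methoxyphenyl](imino)methyl}‑3‑hydroxydihydrofuran‑2(3H)‑one (not isolated) | COc1cc(C[C@@]2(O)C(=O)OC[C@@H]2C(=N)c2ccc(OCc3ccccc3)c(OC)c2)ccc1OCc1ccccc1 | intermediate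
17 | (3S,4S)‑4‑[4‑(benzyloxy)‑3‑methoxybenzoyl]‑3‑[4‑(benzyloxy)‑3‑methoxybenzyl]‑3‑hydroxydihydrofuran‑2(3H)‑one | COc1cc(C[C@@]2(O)C(=O)OC[C@@H]2C(=O)c2ccc(OCc3ccccc3)c(OC)c2)ccc1OCc1ccccc1 | intermediate
18 | (3S,4S)‑3‑hydroxy‑4‑(4‑hydroxy‑3‑methoxybenzoyl)‑3‑(4‑hydroxy‑3‑methoxybenzyl)dihydrofuran‑2(3H)‑one | COc1cc(C[C@@]2(O)C(=O)OC[C@@H]2C(=O)c2ccc(O)c(OC)c2)ccc1O | target

## Step count and risk

Total: 9 steps. Longest linear sequence: 7 steps (steps 1, 3, 5, 6, 7, 8, 9 from 1; the branch from 3 through step 2 is equally long).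

**Step 5 (key step).** The most likely failures are reversed regiochemistry (dipole oxygen bonding to C4 instead of the benzyl‑bearing C3) and slow cycloaddition at the trisubstituted alkene, which lets dimerisation of the dipole take over. Ring chlorination of the electron‑rich arene during oxime chlorination is a lesser risk.

The fallback replaces auxiliary control on a butenolide by a metal‑alkoxide‑directed, tartrate‑controlled cycloaddition on an acyclic allylic alcohol, where the alkoxide delivers the dipole oxygen to the adjacent alkene carbon. It sets out from organozinc 6 (made from 2) and hydroximoyl chloride 10 (made from 9) and comes back at 15: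
- Negishi coupling of 6 with commercial 3‑bromofuran‑2(5H)‑one, Pd(PPh3)4, would give 3‑[4‑(benzyloxy)‑3‑methoxybenzyl]furan‑2(5H)‑one F1.
- Reduction with iBu2AlH would give (Z)‑2‑[4‑(benzyloxy)‑3‑methoxybenzyl]but‑2‑ene‑1,4‑diol F2.
- Silylation of the less hindered hydroxyl, remote from the benzyl group, with tBuPh2SiCl/imidazole would give the mono‑silyl ether F3.
- Treatment of F3 with Et2Zn and diisopropyl tartrate, then 10, in CHCl3 at 0 °C should give the 5‑(hydroxymethyl)isoxazoline F4. The (S,S) tartrate is chosen on the assumption that the facial sense of the parent allyl alcohol case carries over; otherwise its mirror image is used.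
- Oxidation of the primary alcohol with TEMPO/PhI(OAc)2 in aqueous MeCN would give the acid F5.
- Bu4NF followed by acidification would remove the silyl group and close the lactone to 15.

**Step 3.** Conjugate addition of the benzylzinc reagent to the butenolide, or ionisation of the allylic acetal by zinc halide or zerovalent palladium with erosion of the C5 configuration, would lower the yield and the stereochemical purity of 7. The fallback reverses the polarity of the coupling; it sets out from 5 and comes back at 7. Stannylation of 5 with (Bu3Sn)2 and Pd(PPh3)4 in hot toluene would give (5R)‑5‑(l‑menthyloxy)‑3‑(tributylstannyl)furan‑2(5H)‑one F6. Stille coupling of F6 with chloride 2 would then give 7.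

**Step 7.** In the ring‑opened aldehyde carboxylate the hydrogen at C3a is α to both the aldehyde and the C=N bond. β‑Elimination that opens the isoxazoline at C6a–O, or epimerisation at C3a before hydride arrives, would divert material. The fallback never exposes the open aldehyde to base; it sets out from 13 and comes back at 17. Acid‑catalysed exchange of the lactol hydroxyl with thiophenol (PhSH, cat. TsOH, CH2Cl2) would give the 4‑(phenylthio) lactone F7. Excess Raney Ni under H2 with B(OH)3 would then cleave the C–S bond and the N–O bond in one operation and give 17 directly.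

**Step 8.** Reduction of the intermediate aryl ketimine to the amine, followed by lactamisation, is the main risk. Retro‑aldol cleavage of the tertiary aldol and partial loss of benzyl groups on the nickel surface are possible as well. The fallback inverts the order of the last two operations and avoids hydrogen altogether; it sets out from 15 and comes back at 18. Debenzylation with BCl3 and pentamethylbenzene in CH2Cl2 at −78 °C would give the bis‑phenol (3aS,6aS)‑6a‑(4‑hydroxy‑3‑methoxybenzyl)‑3‑(4‑hydroxy‑3‑methoxyphenyl)‑3a,4‑dihydrofuro[3,4‑d]isoxazol‑6(6aH)‑one F8. N–O cleavage with Mo(CO)6 in MeCN/H2O at 80 °C would then give 18.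

## Further compounds

F1 | step 5 | 3‑[4‑(benzyloxy)‑3‑methoxybenzyl]furan‑2(5H)‑one | O=C1OCC=C1Cc1ccc(OCc2ccccc2)c(OC)c1
F2 | step 5 | (Z)‑2‑[4‑(benzyloxy)‑3‑methoxybenzyl]but‑2‑ene‑1,4‑diol | OC/C=C(\CO)Cc1ccc(OCc2ccccc2)c(OC)c1
F3 | step 5 | (Z)‑2‑[4‑(benzyloxy)‑3‑methoxybenzyl]‑4‑[(tert‑butyldiphenylsilyl)oxy]but‑2‑en‑1‑ol | OC/C(Cc1ccc(OCc2ccccc2)c(OC)c1)=C\CO[Si](c1ccccc1)(c1ccccc1)C(C)(C)C
F4 | step 5 | [(4S,5S)‑5‑[4‑(benzyloxy)‑3‑methoxybenzyl]‑3‑[4‑(benzyloxy)‑3‑methoxyphenyl]‑4‑{[(tert‑butyldiphenylsilyl)oxy]methyl}‑4,5‑dihydroisoxazol‑5‑yl]methanol | COc1cc(C[C@@](ON=C2c3ccc(OCc4ccccc4)c(OC)c3)(CO)[C@@H]2CO[Si](c2ccccc2)(c2ccccc2)C(C)(C)C)ccc1OCc1ccccc1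
F5 | step 5 | (4S,5S)‑5‑[4‑(benzyloxy)‑3‑methoxybenzyl]‑3‑[4‑(benzyloxy)‑3‑methoxyphenyl]‑4‑{[(tert‑butyldiphenylsilyl)oxy]methyl}‑4,5‑dihydroisoxazole‑5‑carboxylic acid | COc1cc(C[C@@](ON=C2c3ccc(OCc4ccccc4)c(OC)c3)(C(=O)O)[C@@H]2CO[Si](c2ccccc2)(c2ccccc2)C(C)(C)C)ccc1OCc1ccccc1
F6 | step 3 | (5R)‑5‑(l‑menthyloxy)‑3‑(tributylstannyl)furan‑2(5H)‑one | O=C1O[C@@H](O[C@@H]2C[C@H](C)CC[C@H]2C(C)C)C=C1[Sn](CCCC)(CCCC)CCCC
F7 | step 7 | (3aR,6aS)‑6a‑[4‑(benzyloxy)‑3‑methoxybenzyl]‑3‑[4‑(benzyloxy)‑3‑methoxyphenyl]‑4‑(phenylthio)‑3a,4‑dihydrofuro[3,4‑d]isoxazol‑6(6aH)‑one (C4 epimers) | COc1cc(C[C@@]2(ON=C3c4ccc(OCc5ccccc5)c(OC)c4)C(=O)OC(Sc4ccccc4)[C@@H]23)ccc1OCc1ccccc1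
F8 | step 8 | (3aS,6aS)‑6a‑(4‑hydroxy‑3‑methoxybenzyl)‑3‑(4‑hydroxy‑3‑methoxyphenyl)‑3a,4‑dihydrofuro[3,4‑d]isoxazol‑6(6aH)‑one | COc1cc(C[C@@]2(ON=C3c4ccc(O)c(OC)c4)C(=O)OC[C@@H]23)ccc1O
A1 | alternative 1 | 2‑[4‑(benzyloxy)‑3‑methoxyphenyl]‑1,3‑dithiane | COc1cc(C2SCCCS2)ccc1OCc1ccccc1
A2 | alternative 1 | (3R,4R)‑3‑[4‑(benzyloxy)‑3‑methoxybenzyl]‑4‑{2‑[4‑(benzyloxy)‑3‑methoxyphenyl]‑1,3‑dithian‑2‑yl}dihydrofuran‑2(3H)‑one | COc1cc(C[C@H]2C(=O)OC[C@@H]2C2(c3ccc(OCc4ccccc4)c(OC)c3)SCCCS2)ccc1OCc1ccccc1
A3 | alternative 2 | 3‑[4‑(benzyloxy)‑3‑methoxyphenyl]‑3‑oxopropyl 3‑[4‑(benzyloxy)‑3‑methoxyphenyl]‑2‑oxopropanoate | COc1cc(CC(=O)C(=O)OCCC(=O)c2ccc(OCc3ccccc3)c(OC)c2)ccc1OCc1ccccc1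
A4 | alternative 3 | methyl 3‑[4‑(benzyloxy)‑3‑methoxyphenyl]‑2‑oxopropanoate | COC(=O)C(=O)Cc1ccc(OCc2ccccc2)c(OC)c1
A5 | alternative 3 | (Z)‑{[1‑[4‑(benzyloxy)‑3‑methoxyphenyl]‑3‑[(tert‑butyldimethylsilyl)oxy]prop‑1‑en‑1‑yl]oxy}trimethylsilane | COc1cc(/C(O[Si](C)(C)C)=C/CO[Si](C)(C)C(C)(C)C)ccc1OCc1ccccc1
A6 | alternative 3 | methyl (2S,3S)‑2‑[4‑(benzyloxy)‑3‑methoxybenzyl]‑4‑[4‑(benzyloxy)‑3‑methoxyphenyl]‑3‑{[(tert‑butyldimethylsilyl)oxy]methyl}‑2‑hydroxy‑4‑oxobutanoate | COc1cc(C[C@@](O)(C(=O)OC)[C@H](CO[Si](C)(C)C(C)(C)C)C(=O)c2ccc(OCc3ccccc3)c(OC)c2)ccc1OCc1ccccc1
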